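(The numbers of this flask belong to no real substance.)

In this flask I set two first-order rates of the electrophile side by side: nucleophile at a concentration equal to the electrophile charge, a reckoned case, gave 0.110 h⁻¹, faster than the forward slide into dormant form at 0.043 h⁻¹.

electrophile 0.050 M; buffer base 0.0100 M; buffer acid 0.0150 M; solid nucleophile 0.0600 M; scavenger 0.0750 M; time 30 h

    buffer acid ⇌ buffer base + acid, settled at all times (K1 = 2.0 × 10⁻⁹ M)
    electrophile ⇌ dormant form (K2 = 9.2, k2 = 0.043 h⁻¹)
    protonated nucleophile ⇌ nucleophile + acid, settled at all times (K3 = 1.6 × 10⁻⁷ M)
    solid nucleophile ⇌ nucleophile, rate k4*(cs4 - [nucleophile]) while solid is left; crystals form when [nucleophile] > cs4 (cs4 = 45 mM, k4 = 0.22 h⁻¹)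
    electrophile + leaving group ⇌ idle adduct, settled at all times (K5 = 24 M⁻¹)
    scavenger + leaving group → scavenged by-product (k6 = 70 M⁻¹ h⁻¹)
    electrophile + nucleophile → acid + target + leaving group (k7 = 2.2 M⁻¹ h⁻¹)

- acid is the free proton; pH is minus the decimal logarithm of its molar concentration
- what is said of leaving group includes idle adduct
- solid nucleophile is a solid; its amount is given per volume of the solution
- at the start none of the solid nucleophile is in solution
- what has gone from electrophile into another species counts as reacted, even if it can come back
- run time (flask): 30 h

1. part of the electrophile that has reacted at 30 h
2. pH of the solution at 30 h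

I divided the rate of target formation by the forward rate into dormant form, and time dropped out. What stayed was a branch ratio, target made per dormant form made. It equals n times the branch number 2.56, the ratio when free nucleophile equals the electrophile charge. Here n is free nucleophile as a fraction of the electrophile charge, and p is target on the same scale.

Each target released one acid. I let buffer base take up the first 0.200. After that, each target cost two nucleophiles, one consumed and one protonated. So with the solid dissolved, n was 1.40 minus two times p.

| p | n | branch ratio |
|---|---|---|
| 0.200 | 0.900 | 2.30 |
| 0.5 | 0.400 | 1.02 |
| 0.700 | 0 | 0 |

The first row took n at the solubility limit, so I read its ratio as an upper figure for that stage, not as a state of the flask. In the second row the ratio stood at about 1. The third row was the ceiling on target, with free nucleophile as the limiting reagent once acid was charged against it.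

I committed to the second row for 30 h. I ran the electrophile's loss at that row's rate, 0.0870 h⁻¹, and ignored any return from dormant form. That gave 92.6 % reacted. Free against protonated nucleophile, n against p minus 0.200, gave pH 6.92.

The forecast said 92 % and pH 6.85, slightly below my two figures, holding that the remaining nucleophile “becomes the buffer and sets the pH”.

The simulation gave 92.3 % and pH 6.86, so the forecast stood. In the flask at 30.0 h, the reacted part held 41.1 % as dormant form beside 51.2 % as target. Free nucleophile stood at n = 0.370, and the branch ratio, forward step alone, was 0.95. In the neighbouring flask with 0.036 M of solid nucleophile, the same reckoning starts from 0.920 and puts the ceiling at 0.460, lower than the flask's. That neighbour reacted 85.9 %. Its n stood at 0.130, its branch ratio at 0.332, and its target at 39.3 %.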